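**Remark:** the target is taken exactly as drawn. Chain atoms are numbered C1 (OCH2) to C8 (lactone carbonyl); C9 is the exocyclic methylene on C7 and C10 the methyl on C3. Rings A and B are the benzene and pyranone rings of the coumarin, ring C is the lactone. Both enantiomers of epichlorohydrin are taken as commercial.

## Analysis of the target

The target is a ten-carbon chain that carries the 7-oxycoumarin (rings A and B) as an aryl ether at C1 and ends in ring C, an α-methylene-γ-butyrolactone made of the lactone oxygen, C5, C6, C7 and C8, with C7=C9 exocyclic. It has three stereocenters: C2 (R, secondary carbinol), C3 (S, tertiary carbinol) and C5 (S, lactone carbinol). C2 and C3 are related as the anti addition of two oxygens across an (E)-C2=C3 alkene. The C3 hydroxyl and the C5 oxygen are 1,3-syn in the extended chain, separated only by the C4 methylene, with no ring to relay one to the other. Ring C is the most fragile function: C7=C9 is a Michael acceptor toward phenoxides, alkoxides and phosphines, and the double bond moves into the ring under base. The coumarin lactone (ring B) opens in hydroxide or alkoxide and rules out carbanion chemistry once it is present, and an allylic C1–O bond to this acidic phenol would be ionised by low-valent palladium or nickel. The difficulty is therefore not size but placing three oxygen-bearing stereocenters on an open chain, without protecting groups, while two electrophilic lactones restrict what can be done late.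

## Retrosynthetic reasoning

**12 to 11 (O–C8 and C7–C8).** Ring C is opened by removing C8. The exocyclic C7=C9 pair is read as a terminal alkyne and C8 as a carbonyl unit taken up in a palladium-catalysed cyclocarbonylation, which leads to the open-chain alkynyl triol 11. The cut is made here and not at C5–C6 for three reasons: C5 becomes an ordinary secondary carbinol whose configuration can be bought; the most fragile ring is made in the last step under neutral conditions; and no protecting group is needed, because ring size alone distinguishes the C5 hydroxyl from those on C2 and C3. The forward reaction must bond the carbonyl carbon to the internal alkyne carbon C7 and to the C5 oxygen, and leave the double bond exocyclic.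

**11 to 10 (C3–OH).** The C2/C3 diol is the anti-addition product of an (E)-alkene, so it is traced to the trans epoxide 10, opened by an oxygen nucleophile at the tertiary C3 with inversion. The forward hydrolysis must be regioselective for C3 and stereospecific.

**10 to 8 and 9 (C1–OAr).** The aryl ether is cut to the primary epoxy alcohol 8 and the phenol 9, joined by dehydrative etherification. This brings the coumarin in after all organometallic steps and after the alkene has been consumed, so no allylic aryl ether ever exists.

**8 to 7 (both epoxide C–O bonds).** The epoxide comes from tartrate-controlled epoxidation of the (E)-allylic alcohol 7. C2 and C3 are set together in one catalytic event under reagent control. The C1 hydroxyl serves first as the directing group and then as the anchor for 9.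

**7 to 5, through 6 (C6–C7).** The alkyne arm is cut to an ethynyl anion and the terminal epoxide 6, formed in the flask from chlorohydrin 5. The (E) double bond holds the C1 alkoxide out of reach of the epoxide, so no protection is needed.

**5 to 2 (C3–C10 and C1–C2).** The trisubstituted (E)-allylic alcohol is cut to the terminal alkyne 2 by a syn methyl-metalation followed by hydroxymethylation of the alkenyl metal. The step fixes the alkene geometry and is only possible while neither lactone is present.

**2 to 1 (C3–C4).** The first alkyne arm is cut to an ethynyl anion and the epoxide terminus of 1. This buys C5 and keeps the chloride as the latent second epoxide. Compound 1 thus serves as the C4–C5–C6 linchpin whose two methylene ends are alkynylated in turn: one alkyne becomes C2/C3, the other C7/C9.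

## Alternatives that were turned down

**Alternative 1:** the textbook disconnection at C5–C6 together with the lactone C–O bond. The forward key step is a zinc- or indium-mediated Barbier addition of a 2-(bromomethyl)acrylate ester to the acetonide-protected aldehyde A1, with lactonisation in the flask and acetal removal afterwards. It was turned down for three reasons. The only resident control element for C5 is the fully substituted β-carbon C3; open-chain 1,3-induction from such a centre is weak and, where it operates through polar or chelate models, tends toward 1,3-anti, whereas the target needs 1,3-syn. A1 needs a diol protection, a two-carbon arm and an alkene cleavage next to the coumarin C3=C4 bond, several steps more than the route below. The final acid deprotection would expose the new lactone to a free tertiary hydroxyl in a 1,3 position.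

**Alternative 2:** a ring-template relay. The disconnection is at the C2–O and C3–O bonds of the six-membered lactone A2, in which C1 is the carbonyl and the C5 oxygen is the ring oxygen. The forward key step is an osmium-catalysed cis-dihydroxylation of A2 on the face opposite the C5 substituent, which would give A3 and fix C2 and C3 from C5 in one event. It was turned down because C1 then sits at the carboxyl level: it must be reduced and etherified selectively at C1 beside three other free hydroxyls. A2 also needs a (Z)-selective construction, and ring-closing metathesis of an acrylate is not compatible with the alkyne. The count exceeds ten steps, which costs more than the saved chiral catalyst.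

**Alternative 3:** disconnection at C3–C4. The forward key step is a nickel-catalysed reductive coupling of the (Z)-alkenyl iodide A4, which already carries the coumarin ether, with the terminal epoxide A5 to give the (Z)-homoallylic alcohol A6. A ligand-controlled osmium cis-dihydroxylation would then give the C2/C3 diol directly. It was turned down because the allylic C1–O bond to an acidic phenol is exposed to low-valent nickel and should ionise. Trisubstituted alkenyl iodides are also poor partners in this coupling, the (Z) geometry brings the C5 hydroxyl within reach of C1, and the alkyne must be silyl-masked and unmasked.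

Key step: step 7

## Route

Step 1
Reactants: 1 (R)-epichlorohydrin
Product: 2 (2R)-1-chloropent-4-yn-2-ol
Conditions: acetylene (excess), n-BuLi, THF, −78 °C; BF3·OEt2; then 1, −78 °C; aq. NH4Cl
Reagents that add atoms: acetylene, C#C
Why: Yamaguchi–Hirao alkynylation: the BF3-activated epoxide is opened by lithium acetylide at its unsubstituted carbon, the chloride is untouched at −78 °C, and the C–O bond at the stereocenter (later C5) is never broken, so its configuration is that of 1.

Step 2
Reactants: 2 (2R)-1-chloropent-4-yn-2-ol
Product: 5 (2E,5R)-6-chloro-3-methylhex-2-ene-1,5-diol, via alkenyldimethylalane 3 (not isolated), via lithium alkenylalanate 4 (not isolated)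
Conditions: Me3Al (3 equiv), Cp2ZrCl2 (25 mol%), CH2Cl2, 0 °C to rt; volatiles off; n-BuLi, THF/hexane, −78 °C; (CH2O)n, −78 °C to rt; aq. potassium sodium tartrate
Reagents that add atoms: trimethylaluminium, C[Al](C)C; paraformaldehyde (as formaldehyde), C=O
Why: Negishi zirconium-catalysed carboalumination adds methyl to the internal and aluminium to the terminal alkyne carbon in a syn fashion (3); the ate complex 4 transfers the alkenyl group to formaldehyde with retention, which should give the (E)-allylic alcohol; the hydroxyl travels as its aluminium alkoxide and room temperature keeps the kinetic syn adduct from isomerising.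

Step 3
Reactants: 5 (2E,5R)-6-chloro-3-methylhex-2-ene-1,5-diol
Product: 7 (2E,5S)-3-methyloct-2-en-7-yne-1,5-diol, via terminal epoxide 6 (not isolated)
Conditions: lithium acetylide–ethylenediamine complex (4 equiv), DMSO, 0 °C to rt; aq. NH4Cl
Reagents that add atoms: lithium acetylide–ethylenediamine complex, [Li]C#C.NCCN
Why: The C5 alkoxide closes the chlorohydrin to epoxide 6 and the acetylide opens it at the CH2 terminus (SN2 epoxide alkynylation); the C5–O bond is never broken (the descriptor changes only through ligand priorities) and the (E) double bond keeps the C1 alkoxide away from the epoxide.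

Step 4
Reactants: 7 (2E,5S)-3-methyloct-2-en-7-yne-1,5-diol
Product: 8 (2S)-1-[(2R,3R)-3-(hydroxymethyl)-2-methyloxiran-2-yl]pent-4-yn-2-ol
Conditions: Ti(OiPr)4 (20 mol%), D-(−)-diethyl tartrate (24 mol%), t-BuOOH (2 equiv, decane), 4 Å MS, CH2Cl2, −20 °C
Reagents that add atoms: tert-butyl hydroperoxide, CC(C)(C)OO
Why: Katsuki–Sharpless asymmetric epoxidation: with D-(−)-tartrate an (E)-3-methyl-2-alken-1-ol of the geraniol type should give the (2R,3R)-epoxide, so C2 and C3 are set together under reagent control, independent of the remote C5 carbinol; the alkyne and the secondary alcohol are not oxidised.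

Step 5
Reactants: 8 (2S)-1-[(2R,3R)-3-(hydroxymethyl)-2-methyloxiran-2-yl]pent-4-yn-2-ol; 9 umbelliferone (7-hydroxy-2H-chromen-2-one)
Product: 10 7-({(2R,3R)-3-[(2S)-2-hydroxypent-4-yn-1-yl]-3-methyloxiran-2-yl}methoxy)-2H-chromen-2-one
Conditions: PPh3, DIAD, THF, 0 °C to rt
Reagents that add atoms: none
Why: Mitsunobu etherification: the primary C1 hydroxyl is activated in preference to the hindered secondary C5 hydroxyl and displaced by the acidic phenol 9; the neutral conditions leave the epoxide, the alkyne and the coumarin lactone intact and touch no stereocenter.

Step 6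
Reactants: 10 7-({(2R,3R)-3-[(2S)-2-hydroxypent-4-yn-1-yl]-3-methyloxiran-2-yl}methoxy)-2H-chromen-2-one
Product: 11 7-{[(2R,3S,5S)-2,3,5-trihydroxy-3-methyloct-7-yn-1-yl]oxy}-2H-chromen-2-one
Conditions: HClO4 (5 mol%), THF/H2O (3:1), 0 °C to rt
Reagents that add atoms: water, O
Why: Acid-catalysed epoxide hydrolysis: water attacks the protonated trisubstituted epoxide at the tertiary C3 anti to the leaving oxygen (inversion, R to S), while C2, deactivated by the aryloxymethyl group, keeps its oxygen and configuration, which gives the anti diol; the C5 hydroxyl could reach C3 only through a four-membered ring.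

Step 7
Reactants: 11 7-{[(2R,3S,5S)-2,3,5-trihydroxy-3-methyloct-7-yn-1-yl]oxy}-2H-chromen-2-one
Product: 12 7-({(2R,3S)-2,3-dihydroxy-3-methyl-4-[(2S)-4-methylidene-5-oxooxolan-2-yl]butyl}oxy)-2H-chromen-2-one (the target)
Conditions: PdCl2(PPh3)2 (5 mol%), SnCl2 (5 mol%), CO (7 atm), MeCN, 75 °C
Reagents that add atoms: carbon monoxide, [C-]#[O+]
Why: This is the palladium-catalysed cyclocarbonylation of a homopropargylic alcohol, the closest known reaction type, here applied to an unprotected triol. Divalent palladium, carbon monoxide and the C5 hydroxyl form an alkoxycarbonyl–palladium species; the tethered alkyne inserts cis into its Pd–C bond, so C8 bonds to the internal carbon C7 and palladium ends on C9; protonolysis of that vinyl–palladium bond by the acid released in the first event frees the exocyclic methylene and returns divalent palladium. Ring C (O, C8, C7, C6, C5) closes in the 5-exo-dig mode, the O–C8 bond being made before the C8–C7 bond. No stereocenter is created: C2, C3 and C5 are carried through unchanged because no bond to them is broken. The step needs site selectivity among three hydroxyls, and ring size secures it: only the C5 alkoxycarbonyl reaches the alkyne through a five-membered transition state, whereas the C3 and C2 hydroxyls would need seven- and eight-membered rings. It also needs the double bond to stay exocyclic, which the base-free medium and the absence of any later step secure. The coumarin, the aryl ether and the 1,2-diol take no part in the cycle, and the carbon monoxide pressure with the phosphine–tin chloride ligand set keeps palladium on the carbonylation path and away from plain hydroalkoxylation of the alkyne.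

## Compound list

1 | (R)-epichlorohydrin, (2R)-2-(chloromethyl)oxirane | ClC[C@H]1CO1 | starting material
2 | (2R)-1-chloropent-4-yn-2-ol | C#CC[C@H](CCl)O | intermediate
3 | [(1E,4R)-5-chloro-4-(dimethylalumanyloxy)-2-methylpent-1-en-1-yl]dimethylalumane | C[Al](C)/C=C(C)/C[C@H](CCl)O[Al](C)C | intermediate (not isolated)
4 | lithium butyl[(1E,4R)-5-chloro-4-(dimethylalumanyloxy)-2-methylpent-1-en-1-yl]dimethylaluminate | [Li+].CCCC[Al-](C)(C)/C=C(C)/C[C@H](CCl)O[Al](C)C | intermediate (not isolated)
5 | (2E,5R)-6-chloro-3-methylhex-2-ene-1,5-diol | OC/C=C(C)/C[C@H](CCl)O | intermediate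
6 | (2E)-3-methyl-4-[(2R)-oxiran-2-yl]but-2-en-1-ol | OC/C=C(C)/C[C@@H]1CO1 | intermediate (not isolated)
7 | (2E,5S)-3-methyloct-2-en-7-yne-1,5-diol | OC/C=C(C)/C[C@H](CC#C)O | intermediate
8 | (2S)-1-[(2R,3R)-3-(hydroxymethyl)-2-methyloxiran-2-yl]pent-4-yn-2-ol | OC[C@H]1O[C@]1(C)C[C@H](CC#C)O | intermediate
9 | umbelliferone, 7-hydroxy-2H-chromen-2-one | O=c1ccc2ccc(O)cc2o1 | starting material
10 | 7-({(2R,3R)-3-[(2S)-2-hydroxypent-4-yn-1-yl]-3-methyloxiran-2-yl}methoxy)-2H-chromen-2-one | O=c1ccc2ccc(OC[C@H]3O[C@]3(C)C[C@H](CC#C)O)cc2o1 | intermediate
11 | 7-{[(2R,3S,5S)-2,3,5-trihydroxy-3-methyloct-7-yn-1-yl]oxy}-2H-chromen-2-one | C#CC[C@@H](C[C@](C)(O)[C@H](O)COc1ccc2ccc(=O)oc2c1)O | intermediate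
12 | 7-({(2R,3S)-2,3-dihydroxy-3-methyl-4-[(2S)-4-methylidene-5-oxooxolan-2-yl]butyl}oxy)-2H-chromen-2-one | C=C1C[C@@H](C[C@](C)(O)[C@H](O)COc2ccc3ccc(=O)oc3c2)OC1=O | target

## Step count and risk

Total step count: 7. Longest linear sequence: 7 steps (1 to 12); the phenol 9 enters at step 5. No protecting group is used.

**Step 7 (key step).** The most likely failure is diversion of palladium into hydroalkoxylation or ketal formation at the alkyne by the 1,3-related C3 and C5 hydroxyls, or sequestration of the catalyst by the 1,2-diol; migration of the new double bond into the ring on prolonged heating is the second concern. The fallback closes ring C on a simpler substrate, before the tertiary alcohol and the coumarin exist. It sets out from 7: the same cyclocarbonylation on this diol, whose remote (E)-allylic hydroxyl cannot reach the alkyne, should give (5R)-5-[(2E)-4-hydroxy-2-methylbut-2-en-1-yl]-3-methylideneoxolan-2-one F1. Katsuki–Sharpless epoxidation with D-(−)-diethyl tartrate, which leaves the electron-poor methylene lactone alone, should give (5S)-5-{[(2R,3R)-3-(hydroxymethyl)-2-methyloxiran-2-yl]methyl}-3-methylideneoxolan-2-one F2. Mitsunobu coupling with 9 should give 7-{[(2R,3R)-3-methyl-3-{[(2S)-4-methylidene-5-oxooxolan-2-yl]methyl}oxiran-2-yl]methoxy}-2H-chromen-2-one F3, and the acid hydrolysis of step 6 then returns to the route at 12.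

**Step 6.** The most likely failure is partial loss of stereochemical fidelity at C3 through a carbocation-like opening with some retention, or a competing attack of the C5 hydroxyl on C2. The fallback delivers the C3 oxygen from within the molecule. It sets out from 10: acylation of the C5 hydroxyl (Boc2O, DMAP) should give tert-butyl (2S)-1-[(2R,3R)-2-methyl-3-{[(2-oxo-2H-chromen-7-yl)oxy]methyl}oxiran-2-yl]pent-4-yn-2-yl carbonate F4. With BF3·OEt2 at low temperature its carbonyl oxygen should open the epoxide at C3 in a 6-exo mode with strict inversion, giving the cyclic carbonate 7-{(2R)-2-hydroxy-2-[(4S,6S)-4-methyl-2-oxo-6-(prop-2-yn-1-yl)-1,3-dioxan-4-yl]ethoxy}-2H-chromen-2-one F5. Mild methanolysis (K2CO3, MeOH, 0 °C) returns to the route at 11.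

**Step 4.** The most likely failure is slow turnover and eroded face selectivity because the free C5 hydroxyl competes with the allylic hydroxyl for titanium. The fallback removes the need for a directing group. It sets out from 7: Mitsunobu coupling with 9 at the primary allylic hydroxyl should give 7-{[(2E,5S)-5-hydroxy-3-methyloct-2-en-7-yn-1-yl]oxy}-2H-chromen-2-one F6. Shi epoxidation of its trisubstituted (E)-alkene (D-fructose-derived ketone, KHSO5 as the triple salt 2KHSO5·KHSO4·K2SO4, K2CO3 buffer, MeCN/dimethoxymethane/H2O, 0 °C) should give the (2R,3R)-epoxide and returns to the route at 10.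

**Step 2.** The most likely failure is chelation-assisted (E)-to-(Z) isomerisation of the alkenylalane by the neighbouring aluminium alkoxide, or incomplete alkenyl transfer from the ate complex so that protonolysis to the 1,1-disubstituted alkene competes. The fallback attaches C1 by cross-coupling instead. It sets out from 2: carboalumination as before, quenched at once with I2 at −30 °C, should give (2R,4E)-1-chloro-5-iodo-4-methylpent-4-en-2-ol F7. Stille coupling with tributyl(hydroxymethyl)stannane Bu3SnCH2OH (Pd(PPh3)4, dioxane, 80 °C) proceeds with retention of alkene geometry and returns to the route at 5.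

## Further compounds

F1 | step 7 | (5R)-5-[(2E)-4-hydroxy-2-methylbut-2-en-1-yl]-3-methylideneoxolan-2-one | C=C1C[C@@H](C/C(C)=C/CO)OC1=O
F2 | step 7 | (5S)-5-{[(2R,3R)-3-(hydroxymethyl)-2-methyloxiran-2-yl]methyl}-3-methylideneoxolan-2-one | C=C1C[C@@H](C[C@@]2(C)O[C@@H]2CO)OC1=O
F3 | step 7 | 7-{[(2R,3R)-3-methyl-3-{[(2S)-4-methylidene-5-oxooxolan-2-yl]methyl}oxiran-2-yl]methoxy}-2H-chromen-2-one | C=C1C[C@@H](C[C@@]2(C)O[C@@H]2COc3ccc4ccc(=O)oc4c3)OC1=O
F4 | step 6 | tert-butyl (2S)-1-[(2R,3R)-2-methyl-3-{[(2-oxo-2H-chromen-7-yl)oxy]methyl}oxiran-2-yl]pent-4-yn-2-yl carbonate | O=c1ccc2ccc(OC[C@H]3O[C@]3(C)C[C@H](CC#C)OC(=O)OC(C)(C)C)cc2o1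
F5 | step 6 | 7-{(2R)-2-hydroxy-2-[(4S,6S)-4-methyl-2-oxo-6-(prop-2-yn-1-yl)-1,3-dioxan-4-yl]ethoxy}-2H-chromen-2-one | C#CC[C@H]1C[C@@](C)([C@H](O)COc2ccc3ccc(=O)oc3c2)OC(=O)O1
F6 | step 4 | 7-{[(2E,5S)-5-hydroxy-3-methyloct-2-en-7-yn-1-yl]oxy}-2H-chromen-2-one | O=c1ccc2ccc(OC/C=C(C)/C[C@H](CC#C)O)cc2o1
F7 | step 2 | (2R,4E)-1-chloro-5-iodo-4-methylpent-4-en-2-ol | I/C=C(C)/C[C@H](CCl)O
A1 | alternative 1 | 2-[(4S,5R)-2,2,4-trimethyl-5-{[(2-oxo-2H-chromen-7-yl)oxy]methyl}-1,3-dioxolan-4-yl]acetaldehyde | O=CC[C@]1(C)OC(C)(C)O[C@@H]1COc1ccc2ccc(=O)oc2c1
A2 | alternative 2 | (6S)-4-methyl-6-(prop-2-yn-1-yl)-5,6-dihydro-2H-pyran-2-one | C#CC[C@H]1CC(C)=CC(=O)O1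
A3 | alternative 2 | (3S,4S,6S)-3,4-dihydroxy-4-methyl-6-(prop-2-yn-1-yl)oxan-2-one | C#CC[C@H]1C[C@](C)(O)[C@H](O)C(=O)O1
A4 | alternative 3 | 7-{[(2Z)-3-iodobut-2-en-1-yl]oxy}-2H-chromen-2-one | C/C(I)=C/COc1ccc2ccc(=O)oc2c1
A5 | alternative 3 | trimethyl{3-[(2S)-oxiran-2-yl]prop-1-yn-1-yl}silane | C[Si](C)(C)C#CC[C@H]1CO1
A6 | alternative 3 | 7-{[(2Z,5R)-5-hydroxy-3-methyl-8-(trimethylsilyl)oct-2-en-7-yn-1-yl]oxy}-2H-chromen-2-one | C[Si](C)(C)C#CC[C@@H](C/C(C)=C\COc1ccc2ccc(=O)oc2c1)O
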